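(The runs are calculated with made-up constants, noise included.)

If free monomer leaves a flask by two routes at once, the first thing to ask is what part of the loss ends in chains; I call this the chain share, the selectivity for chains.

| setting | epsilon | theta | Sunday's | Tuesday's |
|---|---|---|---|---|
| free monomer | 0.12 M | 0.24 M | 0.10 M | 0.15 M |
| pre-initiator | 8.5 mol% | 8.5 mol% | 8.5 mol% | 8.5 mol% |
| remark | run made earlier | run made earlier |  |  |
| time |  |  | 8.0 h | 8.0 h |

| run | time / h | monomer in chains / % | free monomer / % |
|---|---|---|---|
| epsilon | 0.333 | 0 | 90.1 |
| epsilon | 0.833 | 2.2 | 78.0 |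
| epsilon | 1.50 | 4.6 | 63.1 |
| epsilon | 2.50 | 9.3 | 43.6 |
| epsilon | 3.00 | 12.5 | 35.2 |
| epsilon | 4.00 | 16.4 | 23.7 |
| epsilon | 6.00 | 19.7 | 11.5 |
| theta | 0.833 | 3.3 | 77.1 |
| theta | 1.50 | 9.8 | 58.7 |
| theta | 2.50 | 18.3 | 36.6 |
| theta | 3.00 | 22.3 | 28.3 |
| theta | 4.00 | 28.3 | 16.4 |
| theta | 5.00 | 32.7 | 9.1 |
| theta | 6.00 | 33.6 | 5.9 |

(each reading ± 0.5 percentage points)

* which of the two ends with the longer chains by the average number of monomer units in a chain (chains begun, living or dead) ("neither" if they lie within 10 %) (Sunday's / Tuesday's / neither)
* average number of monomer units in a chain (chains begun, living or dead) at the end, Sunday's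
* average number of monomer units in a chain (chains begun, living or dead) at the end, Tuesday's

- the average divides the monomer in chains by the number of chains begun, living and dead together
- the earlier runs do not show the number of chains; that part of a forecast is a guess

I kept the books on free monomer, in percent of its charge. At its last reading, at 6.00 h, the epsilon run had lost 88.5 % and held 19.7 % in chains, a chain share of 22.3 %. The theta run, at 6.00 h, had lost 94.1 % and held 33.6 %, a chain share of 35.7 %. Both runs had the same loading, so their charge stands for [pre-initiator] as well as for [free monomer], and the readings can't tell the two apart. A straight line through the two shares rises by 1.12 M⁻¹, the chain-share slope.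

The first entry is what stays free. The epsilon run gives a half-life of 1.92 h, which I used roughly for both flasks, so 8.0 h is 4.17 half-lives and leaves 5.59 %. The second entry is chains. The line was drawn from readings at 6.00 h, and I assumed that its shares still held at 8.0 h; it gives Sunday's a share of 20.0 % and Tuesday's 25.6 %, hence 18.9 % and 24.2 % in chains. The third entry closes my reckoned books: for Sunday's and Tuesday's, I put 75.5 % and 70.2 % elsewhere.

Length is monomer in chains over chains begun. At one loading, and if the same fraction of pre-initiator starts chains, Tuesday's comes out longer by a factor of 1.28, which is outside the margin of 10 %. That fraction isn't in the readings.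

The forecast named Tuesday's, with 2.6 for Sunday's (range 2.1 to 4.5) and 3.5 for Tuesday's (range 2.8 to 6), and said of the count of chains: “The initiated fraction is a guess”.

    pre-initiator → initiator (k = 0.120 h⁻¹)
    monomer in chains + living end → free monomer + living end, rate k2*[living end] as long as [monomer in chains] is above zero (k = 0.520 h⁻¹)
    free monomer → uncatalysed product (k = 0.270 h⁻¹)
    free monomer + living end → monomer in chains + living end, rate k4*[living end]*[free monomer] (k = 49.0 M⁻¹ h⁻¹)
    free monomer + initiator → living end + monomer in chains (k = 86.0 M⁻¹ h⁻¹)

Tuesday's ended longer, 5.21 against 3.61 for Sunday's. At 8.00 h, Tuesday's held 0.00712 M of living end, with 38.3 % of its pre-initiator still unreacted. Its chain share was 26.1 %, against 25.6 % on my line. Read against [pre-initiator], I put the line to Tuesday's flask with 5.1 mol% of pre-initiator, whose charge of pre-initiator equals that of the old loading at 0.0900 M of free monomer. There the line gives 18.9 %, and that flask, with 17.8 % in chains and 6.3 % free monomer left, had a chain share of 19.0 %.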